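## Structural features

The target is a (2S)-flavanone: aromatic ring A (C4a, C5, C6, C7, C8, C8a) is fused to the dihydropyranone ring C (O1, C2, C3, C4, C4a, C8a), and C2 carries ring B, a 2′,4′-dihydroxyphenyl group. Ring A is hexasubstituted, with oxygen at C5, C7 and C8a alternating with carbon at C4a (the C4 acyl carbon), C6 ((E)-3-methylbut-1-enyl) and C8 (prenyl), which is the pattern of a folded polyketide. C2 is the only stereocentre and has no stereogenic neighbour, but it is benzylic to an electron-rich ring, bonded to O1 and β to the C4 carbonyl, so base can erase it by retro-oxa-Michael opening and acid by ionization of C2–O1. The fragile groups are the prenyl double bond next to O7 (protic acid or an electrophile closes a new oxygen ring), the styrene-type double bond at C6 conjugated with a phloroglucinol ring, and four oxidizable phenols. The real difficulty is placing two different carbon chains at C6 and C8 of a nearly symmetric phloroglucinol while keeping a labile C2 intact. The key step uses the C5/C7/C8a oxygen pattern: ring C is made first as a 2-aryl-2,3-dihydropyran-4-one whose enol-ether carbon C4a is nucleophilic and whose O1–C8a bond already tells C8 from C6, while C5–C6–C7 is carried as a dioxinone (a masked acylketene), so ring A closes through the C4a–C5 bond. The priorities at C2 stay O > C1′ > CH2 > H in the open-chain carbinol, the dihydropyranone and the flavanone, so the descriptor is (S) throughout; the precursor and product of the key step were checked atom by atom on this basis and need no correction.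

## Logic of the disconnections

**23 to 21 (through 22).** The two O–CH2 acetal bonds on ring B are cut last. Ring B must stay masked through the enolate chemistry, the thermolysis (no free hydroxyl allowed) and the iodination (a free resorcinol would compete with ring A). The demand is cleavage without protic acid, because C2, the prenyl group beside O7 and the C6 alkenyl group are all acid-sensitive; a silyl triflate/bipyridyl exchange through 22 is therefore planned instead of methanolic acid.

**21 to 19 and 20.** The C6–C1″ bond is cut. The alkene geometry is bought with 20, and C6 is the one ring A position that can be functionalized after the ring exists. The forward coupling must work on a di-ortho-substituted, electron-rich iodide under base mild enough not to open ring C.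

**19 to 18.** The C6–I bond is cut. C6 is the only unsubstituted carbon of ring A and lies ortho to O5 and O7 and para to O1. The electrophile must choose C6 over the prenyl double bond and over ring B.

**18 to 14 (through 15, 16 and 17).** The C4a–C5 bond is cut and ring A disappears. This replaces the regiochemical problem of an aromatic ring by a chain in which the prenyl-bearing carbon is already attached to C8a. The demand is that the acylketene be captured intramolecularly and at carbon; 14 therefore carries no free hydroxyl and is used as the mixture of C8 epimers, which converge.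

**14 to 12 (through 13).** The O1–C8a bond and the O–Si bond are cut. Cyclodehydration of a δ-hydroxy-β-diketone never touches the C2–O bond, so configuration is retained. The acid must be weak enough for the acetals and the benzylic carbinol, hence a triethylsilyl ether that leaves with pyridinium tosylate, and ring closure must precede any aldol aromatization of the chain.

**12 to 11 and 6.** The C4–C4a bond is cut. This separates an achiral C5–C8a piece carrying the prenyl group from a small chiral C2–C4 piece. The forward Claisen step needs the terminal carbon of a dianion to attack an amide that cannot over-add.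

**11 to 9 and 10, then 9 to 7 and 8.** The C8–C1‴ and C8–C8a bonds are cut. Both are enolate bond formations at the same exocyclic carbon of a commercial dioxinone. The demand is C- over O-alkylation and mono- over dialkylation.

**6 to 5 to 4.** The O–Si bond and then the C2–H bond are cut. The stereocentre comes from catalyst-controlled hydride delivery to an aryl ketone, a reduction whose facial sense is well established, rather than from an auxiliary aldol.

**4 to 2 and 3, then 2 to 1.** The C2–C3 bond and the two O–CH2 bonds are cut, leading to a commercial benzoate and a commercial amide. The ester has no α-hydrogen, so only the amide can serve as the nucleophile.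

## Other disconnections considered

**Alternative 1:** Ring A is cut at C8–C8a and C6–C7. Forward, cyclobutenone A2 and siloxyalkyne A3 are heated: four-electron ring opening, [2+2] addition, a second ring opening and six-electron closure (Danheiser benzannulation) would give phenol A1.
- In favour: both carbon chains of ring A and three differentiated oxygens are placed in one metal-free step. The C6 alkenyl group is present before ring A exists, so no iodination next to a prenyl group and no cross-coupling on a free phenol is needed; on this point Alternative 1 is better than the chosen plan. Its pericyclic cascade also has direct precedent, which step 9 lacks.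
- Against: O5 emerges as an ethyl ether, whose cleavage needs boron trihalides or hot thiolate that the prenyl group, the alkenyl group and a flavanone would not tolerate. The alkenyl group of A2 offers the dienylketene a second terminus for closure. Ring C and C2 are not addressed: C-acylation at C4a and an enantioselective oxa-Michael closure would still be needed, and the latter has no general solution and passes through base-labile intermediates.
- Comparison: both plans end in the same electrocyclization of a dienylketene. Alternative 1 solves the substitution of ring A more directly; the chosen plan sets C2 early by a reliable reduction and lets ring C direct the closure. With two or three steps each for A2 and A3 and at least five after A1, the step count would not be lower.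

**Alternative 2:** The C2–C3 bond is cut. Forward, Rh2(PTTL)4 (the enantiomer that delivers the (2S)-flavanone), a chiral carboxylate of divalent rhodium, would decompose diazoketone A5, and the carbenoid carbon C3 would insert into a benzylic C–H bond next to O1 to give A4.
- In favour: ring C and C2 would be made in one catalytic step from an achiral substrate, with no base and no chalcone. The stereocentre is created last and cannot be eroded earlier. The final unmasking is a fourfold desilylation with buffered fluoride, milder than the acetal cleavage of the chosen plan; on this point Alternative 2 is better.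
- Against: six-membered insertion competes with attack of the O1 lone pair on the carbenoid followed by a [1,2] benzyl shift (Stevens shift), which would contract ring C. Two nucleophilic double bonds and the electron-rich ring B are further targets. Carbenoids bearing only an acyl group are the least selective class with chiral carboxylate catalysts. A5 needs a hexasubstituted, doubly ortho-flanked benzoic acid to be converted into a diazoketone, and its ring A must first be assembled with the same regiochemical problem.
- Comparison: the end would be shorter, but the whole route would not be, and the mechanistic risk is one of chemoselectivity among several fast pathways, against feasibility of a single pathway in the chosen plan.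

**Alternative 3:** The C4a–C4, C4–C3 and O1–C2 bonds are cut. Forward, iodophenol A7, CO and alkyne A8 would combine under PdCl2(PPh3)2 (divalent palladium) and diethylamine: oxidative addition, CO insertion, acyl–alkynyl coupling and amine-assisted 6-endo closure to flavone A6.
- In favour: three bonds and ring C form in one step from simple pieces, and the reaction type is established for flavones; in convergence and precedent Alternative 3 is better than the chosen key step.
- Against: A6 is flat at C2. The stereocentre would have to come from an enantioselective conjugate reduction of C2=C3 in the presence of the prenyl and alkenyl double bonds, which hydrogenation would not spare. The iodide of A7 is flanked by two oxygen substituents and electron-rich, so CO insertion may lose to direct coupling and five-membered closure. Four acetals instead of two must be removed from an acid-sensitive product, and A7 itself needs the hexasubstituted ring.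
- Comparison: skeleton assembly is more economical, but stereochemistry is deferred to a step with poor prospects, whereas the chosen plan carries a secure C2 through neutral or buffered steps.

Key step: step 9

Remark on the chemistry: 1, 3, 7, 8, 10 and 20 are taken to be commercially available.
Remark on the chemistry: 22 is drawn fully silylated; incomplete silylation of the hydrogen-bonded O5 would change nothing, since water returns all four phenols.

## Steps

Step 1
Reactants: 1 methyl 2,4-dihydroxybenzoate
Product: 2 methyl 2,4-bis(methoxymethoxy)benzoate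
Conditions: NaH, DMF, 0 °C; MOMCl, 0 °C → rt
Reagents that add atoms: chloromethyl methyl ether, COCCl
Why: Williamson-type O-alkylation of both phenoxides; full deprotonation with NaH is used because the hydroxyl next to the ester is hydrogen-bonded and sluggish with amine bases.

Step 2
Reactants: 2 methyl 2,4-bis(methoxymethoxy)benzoate; 3 N-methoxy-N-methylacetamide
Product: 4 3-[2,4-bis(methoxymethoxy)phenyl]-N-methoxy-N-methyl-3-oxopropanamide
Conditions: 3 (2.3 equiv), LiN(iPr)2 (2.3 equiv), THF, −78 °C; then 2, −78 → −30 °C; aq. NH4Cl
Reagents that add atoms: none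
Why: Crossed Claisen condensation forming C2–C3: the lithium enolate of 3, used in excess because 4 is deprotonated as it forms, acylates on the ester carbon of 2, which has no α-hydrogen; the acetals are inert to amide bases.

Step 3
Reactants: 4 3-[2,4-bis(methoxymethoxy)phenyl]-N-methoxy-N-methyl-3-oxopropanamide
Product: 5 (3S)-3-[2,4-bis(methoxymethoxy)phenyl]-3-hydroxy-N-methoxy-N-methylpropanamide
Conditions: RuCl[(S,S)-TsDPEN](p-cymene) (cat.), HCO2H/Et3N (5:2), EtOAc, 35 °C
Reagents that add atoms: none
Why: Noyori–Ikariya asymmetric transfer hydrogenation of an aryl ketone; the (S,S)-diamine complex delivers hydride to the face that places the aryl group beside the cymene ligand, the sense that turns aryl alkyl ketones into (S)-carbinols (O > aryl > CH2), and formic acid makes the reduction of this electron-rich ketone irreversible.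

Step 4
Reactants: 5 (3S)-3-[2,4-bis(methoxymethoxy)phenyl]-3-hydroxy-N-methoxy-N-methylpropanamide
Product: 6 (3S)-3-[2,4-bis(methoxymethoxy)phenyl]-N-methoxy-N-methyl-3-(triethylsilyloxy)propanamide
Conditions: Et3SiCl, imidazole, CH2Cl2, 0 °C → rt
Reagents that add atoms: chlorotriethylsilane, CC[Si](Cl)(CC)CC
Why: Silylation removes the only acidic hydrogen of the amide, so step 7 needs no sacrificial base and cannot retro-aldolize; triethylsilyl is chosen over a bulkier group because it leaves with pyridinium tosylate, which the acetals and the benzylic C–O bond tolerate.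

Step 5
Reactants: 7 2,2,6-trimethyl-4H-1,3-dioxin-4-one; 8 acetyl chloride
Product: 9 2,2-dimethyl-6-(2-oxopropyl)-4H-1,3-dioxin-4-one
Conditions: 7 (2 equiv), LiN(SiMe3)2 (2 equiv), THF, −78 °C; then 8 (1 equiv), −78 → −40 °C; aq. NH4Cl
Reagents that add atoms: none
Why: γ-Deprotonation gives the dienolate, which is C-acylated at the exocyclic carbon by the acid chloride (vinylogous Claisen acylation, forming C8–C8a); the second equivalent of dienolate acts as base for the more acidic product.

Step 6
Reactants: 9 2,2-dimethyl-6-(2-oxopropyl)-4H-1,3-dioxin-4-one; 10 prenyl bromide (1-bromo-3-methylbut-2-ene)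
Product: 11 2,2-dimethyl-6-(6-methyl-2-oxohept-5-en-3-yl)-4H-1,3-dioxin-4-one (racemic)
Conditions: K2CO3, acetone, rt (10 in slight deficit)
Reagents that add atoms: none
Why: SN2 C-alkylation of an enolate stabilized by both the ketone and the vinylogous ester with a soft allylic bromide; the new stereocentre (the future C8) is not controlled and need not be, because it becomes an aromatic carbon in step 9.

Step 7
Reactants: 11 2,2-dimethyl-6-(6-methyl-2-oxohept-5-en-3-yl)-4H-1,3-dioxin-4-one; 6 (3S)-3-[2,4-bis(methoxymethoxy)phenyl]-N-methoxy-N-methyl-3-(triethylsilyloxy)propanamide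
Product: 12 6-[(10S)-10-[2,4-bis(methoxymethoxy)phenyl]-2-methyl-6,8-dioxo-10-(triethylsilyloxy)dec-2-en-5-yl]-2,2-dimethyl-4H-1,3-dioxin-4-one (both C5 epimers)
Conditions: 11 (1.6 equiv), LiN(iPr)2 (3.3 equiv), THF, −78 °C; then 6, −78 → −40 °C; aq. NH4Cl
Reagents that add atoms: none
Why: Dianion Claisen condensation forming C4–C4a: the second deprotonation occurs at the methyl group, and this terminal carbon, the most reactive site of the dianion, adds to the Weinreb amide; the chelated tetrahedral intermediate prevents over-addition and survives until the quench, and the carbinol carbon has no acidic hydrogen, so its configuration is untouched.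

Step 8
Reactants: 12 6-[(10S)-10-[2,4-bis(methoxymethoxy)phenyl]-2-methyl-6,8-dioxo-10-(triethylsilyloxy)dec-2-en-5-yl]-2,2-dimethyl-4H-1,3-dioxin-4-one
Product: 14 6-{1-[(2S)-2-[2,4-bis(methoxymethoxy)phenyl]-4-oxo-2,3-dihydro-4H-pyran-6-yl]-4-methylpent-3-enyl}-2,2-dimethyl-4H-1,3-dioxin-4-one (both epimers at the side-chain carbon), via hydroxy diketone 13 (not isolated)
Conditions: PPTS, MeOH, rt; then PPTS, 4 Å MS, ClCH2CH2Cl, 45 °C
Reagents that add atoms: none
Why: Acid-catalysed desilylation, then cyclodehydration of a δ-hydroxy-β-diketone: the C2 hydroxyl adds to the C8a carbonyl (6-exo hemiketal) and water is lost to give the vinylogous ester; the C2–O bond is never broken, so configuration is retained, and closure ties C4 up as a vinylogous ester, which removes the electrophile a competing aldol aromatization would need.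

Step 9
Reactants: 14 6-{1-[(2S)-2-[2,4-bis(methoxymethoxy)phenyl]-4-oxo-2,3-dihydro-4H-pyran-6-yl]-4-methylpent-3-enyl}-2,2-dimethyl-4H-1,3-dioxin-4-one
Product: 18 (2S)-2-[2,4-bis(methoxymethoxy)phenyl]-5,7-dihydroxy-8-(3-methylbut-2-enyl)chroman-4-one, via acylketene 15 (not isolated), via hydroxydienylketene 16 (not isolated), via cyclohexadienone 17 (not isolated)
Conditions: dry PhMe, 110 °C, 14 added over 4 h to a final 2 mM, N2 sweep
Reagents that add atoms: none
Why: Proposed new method: retro-hetero-Diels–Alder loss of acetone from the dioxinone at about 110 °C should unmask acylketene 15, tautomerization of the C7 ketone toward C8 should give hydroxydienylketene 16 (C5=C6, C7=C8, C8a=C4a), and this should close by six-electron electrocyclization, equivalent to attack of the enol-ether carbon C4a on the ketene carbon C5, to cyclohexadienone 17, which aromatizes to the 5,7-diol by loss of the C4a hydrogen. The closest known reaction types are dioxinone thermolysis to acylketenes in biomimetic resorcylate synthesis and the electrocyclization of dienylketenes to phenols in cyclobutenone benzannulations, while C-acylation of a vinylogous ester carbon by an acylketene has not been shown. Ring A is the only ring closed, by C4a–C5 bond formation in a six-membered, 6-endo mode with respect to the ketene C=C bond. No stereocentre is created in 18: C4a of 17 is transient, C8 becomes aromatic so both epimers of 14 converge, and C2 is a spectator because neither base nor acid is present to open ring C. The step needs carbon over oxygen selectivity and intramolecular over intermolecular capture: O1 is a weakly nucleophilic enol-ether oxygen whose acylation would be reversible, 14 has no free hydroxyl, and slow addition at high dilution should keep the ketene from dimerizing or acylating the phenols of 18. The regiochemistry (prenyl at C8, hydrogen at C6) is fixed beforehand by the O1–C8a bond.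

Step 10
Reactants: 18 (2S)-2-[2,4-bis(methoxymethoxy)phenyl]-5,7-dihydroxy-8-(3-methylbut-2-enyl)chroman-4-one
Product: 19 (2S)-2-[2,4-bis(methoxymethoxy)phenyl]-5,7-dihydroxy-6-iodo-8-(3-methylbut-2-enyl)chroman-4-one
Conditions: NIS (1.0 equiv), DMF, −20 → 0 °C, dark
Reagents that add atoms: N-iodosuccinimide, O=C1CCC(=O)N1I
Why: Electrophilic aromatic iodination; C6 is the only unsubstituted carbon of ring A and is activated by O5 and O7 (ortho) and O1 (para), which should make it far more reactive toward a mild iodonium source at low temperature than the acetal-masked ring B or the prenyl double bond.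

Step 11
Reactants: 19 (2S)-2-[2,4-bis(methoxymethoxy)phenyl]-5,7-dihydroxy-6-iodo-8-(3-methylbut-2-enyl)chroman-4-one; 20 (E)-3-methylbut-1-enylboronic acid pinacol ester
Product: 21 (2S)-2-[2,4-bis(methoxymethoxy)phenyl]-5,7-dihydroxy-6-[(E)-3-methylbut-1-enyl]-8-(3-methylbut-2-enyl)chroman-4-one
Conditions: Pd(OAc)2, SPhos, K3PO4, THF/H2O (10:1), 40 °C
Reagents that add atoms: none
Why: Suzuki–Miyaura coupling with retention of the (E) geometry of the alkenylboronate; the bulky electron-rich biarylphosphine should allow oxidative addition and reductive elimination at the di-ortho-substituted iodide near room temperature, and under phosphate the ring A phenoxide lowers the acidity of C3–H, which guards C2 against retro-oxa-Michael opening.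

Step 12
Reactants: 21 (2S)-2-[2,4-bis(methoxymethoxy)phenyl]-5,7-dihydroxy-6-[(E)-3-methylbut-1-enyl]-8-(3-methylbut-2-enyl)chroman-4-one
Product: 23 (2S)-2-(2,4-dihydroxyphenyl)-5,7-dihydroxy-6-[(E)-3-methylbut-1-enyl]-8-(3-methylbut-2-enyl)chroman-4-one, via tetrakis(trimethylsilyl) ether 22 (not isolated)
Conditions: Me3SiOTf, 2,2′-bipyridyl, MeCN, 0 °C → rt; then H2O
Reagents that add atoms: none
Why: Silyl triflate/2,2′-bipyridyl cleavage of aryl methoxymethyl ethers: each acetal is exchanged without protic acid for an aryl silyl ether, and water then hydrolyses all aryl O–Si bonds; the buffered, non-protic medium should spare C2, the prenyl group beside O7 and the C6 alkenyl double bond.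

## Compound list

1 | methyl 2,4-dihydroxybenzoate | COC(=O)c1ccc(O)cc1O | starting material
2 | methyl 2,4-bis(methoxymethoxy)benzoate | COCOc1ccc(C(=O)OC)c(OCOC)c1 | intermediate
3 | N-methoxy-N-methylacetamide | CC(=O)N(C)OC | starting material
4 | 3-[2,4-bis(methoxymethoxy)phenyl]-N-methoxy-N-methyl-3-oxopropanamide | CON(C)C(=O)CC(=O)c1ccc(OCOC)cc1OCOC | intermediate
5 | (3S)-3-[2,4-bis(methoxymethoxy)phenyl]-3-hydroxy-N-methoxy-N-methylpropanamide | CON(C)C(=O)C[C@H](O)c1ccc(OCOC)cc1OCOC | intermediate
6 | (3S)-3-[2,4-bis(methoxymethoxy)phenyl]-N-methoxy-N-methyl-3-(triethylsilyloxy)propanamide | CON(C)C(=O)C[C@H](O[Si](CC)(CC)CC)c1ccc(OCOC)cc1OCOC | intermediate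
7 | 2,2,6-trimethyl-4H-1,3-dioxin-4-one | CC1=CC(=O)OC(C)(C)O1 | starting material
8 | acetyl chloride | CC(=O)Cl | starting material
9 | 2,2-dimethyl-6-(2-oxopropyl)-4H-1,3-dioxin-4-one | CC(=O)CC1=CC(=O)OC(C)(C)O1 | intermediate
10 | prenyl bromide (1-bromo-3-methylbut-2-ene) | CC(C)=CCBr | starting material
11 | 2,2-dimethyl-6-(6-methyl-2-oxohept-5-en-3-yl)-4H-1,3-dioxin-4-one (racemic) | CC(=O)C(CC=C(C)C)C1=CC(=O)OC(C)(C)O1 | intermediate
12 | 6-[(10S)-10-[2,4-bis(methoxymethoxy)phenyl]-2-methyl-6,8-dioxo-10-(triethylsilyloxy)dec-2-en-5-yl]-2,2-dimethyl-4H-1,3-dioxin-4-one (both C5 epimers) | CC(C)=CCC(C1=CC(=O)OC(C)(C)O1)C(=O)CC(=O)C[C@H](O[Si](CC)(CC)CC)c1ccc(OCOC)cc1OCOC | intermediate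
13 | 6-[(10S)-10-[2,4-bis(methoxymethoxy)phenyl]-10-hydroxy-2-methyl-6,8-dioxodec-2-en-5-yl]-2,2-dimethyl-4H-1,3-dioxin-4-one (not isolated) | CC(C)=CCC(C1=CC(=O)OC(C)(C)O1)C(=O)CC(=O)C[C@H](O)c1ccc(OCOC)cc1OCOC | intermediate
14 | 6-{1-[(2S)-2-[2,4-bis(methoxymethoxy)phenyl]-4-oxo-2,3-dihydro-4H-pyran-6-yl]-4-methylpent-3-enyl}-2,2-dimethyl-4H-1,3-dioxin-4-one (both side-chain epimers) | CC(C)=CCC(C1=CC(=O)OC(C)(C)O1)C1=CC(=O)C[C@@H](c2ccc(OCOC)cc2OCOC)O1 | intermediate
15 | 4-[(2S)-2-[2,4-bis(methoxymethoxy)phenyl]-4-oxo-2,3-dihydro-4H-pyran-6-yl]-7-methylocta-1,6-diene-1,3-dione (acylketene, not isolated) | CC(C)=CCC(C(=O)C=C=O)C1=CC(=O)C[C@@H](c2ccc(OCOC)cc2OCOC)O1 | intermediate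
16 | (3E)-4-[(2S)-2-[2,4-bis(methoxymethoxy)phenyl]-4-oxo-2,3-dihydro-4H-pyran-6-yl]-3-hydroxy-7-methylocta-1,3,6-trien-1-one (hydroxydienylketene, not isolated) | CC(C)=CC/C(C1=CC(=O)C[C@@H](c2ccc(OCOC)cc2OCOC)O1)=C(\O)C=C=O | intermediate
17 | (2S)-2-[2,4-bis(methoxymethoxy)phenyl]-7-hydroxy-8-(3-methylbut-2-enyl)-2,3-dihydro-4aH-chromene-4,5-dione (cyclohexadienone, not isolated) | CC(C)=CCC1=C2O[C@H](c3ccc(OCOC)cc3OCOC)CC(=O)C2C(=O)C=C1O | intermediate
18 | (2S)-2-[2,4-bis(methoxymethoxy)phenyl]-5,7-dihydroxy-8-(3-methylbut-2-enyl)chroman-4-one | CC(C)=CCc1c(O)cc(O)c2c1O[C@H](c1ccc(OCOC)cc1OCOC)CC2=O | intermediate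
19 | (2S)-2-[2,4-bis(methoxymethoxy)phenyl]-5,7-dihydroxy-6-iodo-8-(3-methylbut-2-enyl)chroman-4-one | CC(C)=CCc1c(O)c(I)c(O)c2c1O[C@H](c1ccc(OCOC)cc1OCOC)CC2=O | intermediate
20 | (E)-3-methylbut-1-enylboronic acid pinacol ester | CC(C)/C=C/B1OC(C)(C)C(C)(C)O1 | starting material
21 | (2S)-2-[2,4-bis(methoxymethoxy)phenyl]-5,7-dihydroxy-6-[(E)-3-methylbut-1-enyl]-8-(3-methylbut-2-enyl)chroman-4-one | CC(C)=CCc1c(O)c(/C=C/C(C)C)c(O)c2c1O[C@H](c1ccc(OCOC)cc1OCOC)CC2=O | intermediate
22 | (2S)-2-[2,4-bis(trimethylsilyloxy)phenyl]-6-[(E)-3-methylbut-1-enyl]-8-(3-methylbut-2-enyl)-5,7-bis(trimethylsilyloxy)chroman-4-one (not isolated) | CC(C)=CCc1c(O[Si](C)(C)C)c(/C=C/C(C)C)c(O[Si](C)(C)C)c2c1O[C@H](c1ccc(O[Si](C)(C)C)cc1O[Si](C)(C)C)CC2=O | intermediate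
23 | (2S)-2-(2,4-dihydroxyphenyl)-5,7-dihydroxy-6-[(E)-3-methylbut-1-enyl]-8-(3-methylbut-2-enyl)chroman-4-one (CNP0290067.1) | CC(C)=CCc1c(O)c(/C=C/C(C)C)c(O)c2c1O[C@H](c1ccc(O)cc1O)CC2=O | target

## Step count and least certain steps

Total: 12 steps. Longest linear sequence: 10 steps (1 → 2 → 4 → 5 → 6 → 12 → 14 → 18 → 19 → 21 → 23); the dioxinone branch (7 → 9 → 11) joins at step 7.

**Step 9 (key step, proposed new method).** The most likely failures are capture of the ketene at O1 followed by heterolysis of the benzylic C2–O1 bond, which the electron-rich ring B would assist, and intermolecular acylation of the product phenols or ketene dimerization if dilution is insufficient. The fallback uses known reactions and sets out from 14. Thermolysis in toluene at 110 °C with excess methanol should intercept the acylketene by the standard alcohol capture and give methyl 4-[(2S)-2-[2,4-bis(methoxymethoxy)phenyl]-4-oxo-2,3-dihydro-4H-pyran-6-yl]-7-methyl-3-oxooct-6-enoate F1. Treatment with Mg(OMe)2 in methanol should then bring about the Claisen (Dieckmann-type) cyclization known for polyketide 3,5-dioxo esters: the dienolate formed by deprotonation at C8 attacks the ester carbon C5 through C4a, methanol is lost and the ring aromatizes, returning to the route at 18. The cost is exposure of C2 to base, so contact time would be kept short.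

**Step 10.** Electrophilic iodine may instead engage the prenyl double bond with ring closure by O7, or substitute ring B at C5′. The fallback removes the internal nucleophile. From 18, MOMCl and iPr2NEt should alkylate only the non-chelated O7 to give (2S)-2-[2,4-bis(methoxymethoxy)phenyl]-5-hydroxy-7-(methoxymethoxy)-8-(3-methylbut-2-enyl)chroman-4-one F2. NIS should then iodinate ortho to the free O5 to give (2S)-2-[2,4-bis(methoxymethoxy)phenyl]-5-hydroxy-6-iodo-7-(methoxymethoxy)-8-(3-methylbut-2-enyl)chroman-4-one F3. Coupling with 20 as in step 11 should give (2S)-2-[2,4-bis(methoxymethoxy)phenyl]-5-hydroxy-7-(methoxymethoxy)-6-[(E)-3-methylbut-1-enyl]-8-(3-methylbut-2-enyl)chroman-4-one F4, and the conditions of step 12 would remove all three acetals, returning at 23.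

**Step 11.** Protodeiodination of the hindered, electron-rich iodide may outrun transmetallation, and base may open ring C and erode C2. The fallback is a base-free Stille coupling. Tributyl[(E)-3-methylbut-1-enyl]stannane F5, obtainable by hydrostannylation of 3-methylbut-1-yne with Bu3SnH, would be coupled with 19 under Pd2(dba)3 and AsPh3 in DMF at 45 °C, returning at 21.

**Step 12.** Acetal cleavage may stall at the hindered 2′ position, or the Lewis acid may ionize C2–O1 and erode configuration. The fallback moves the acid step to a stage without the alkenyl group and ends with fluoride. From 19, HCl in methanol should give (2S)-2-(2,4-dihydroxyphenyl)-5,7-dihydroxy-6-iodo-8-(3-methylbut-2-enyl)chroman-4-one F6. TBSCl and imidazole should silylate all but the chelated O5 to give (2S)-2-[2,4-bis(tert-butyldimethylsilyloxy)phenyl]-7-(tert-butyldimethylsilyloxy)-5-hydroxy-6-iodo-8-(3-methylbut-2-enyl)chroman-4-one F7. Coupling with 20 as in step 11 should give (2S)-2-[2,4-bis(tert-butyldimethylsilyloxy)phenyl]-7-(tert-butyldimethylsilyloxy)-5-hydroxy-6-[(E)-3-methylbut-1-enyl]-8-(3-methylbut-2-enyl)chroman-4-one F8, and Bu4NF buffered with acetic acid would return at 23.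

**Step 7.** The dianion may deprotonate 6 at C3 instead of adding, followed by loss of silanolate, or the hindered amide may react too slowly. The fallback replaces acylation by aldol addition and oxidation. From 6, iBu2AlH at −78 °C should give (3S)-3-[2,4-bis(methoxymethoxy)phenyl]-3-(triethylsilyloxy)propanal F9. The same dianion of 11 should add to this aldehyde faster than it enolizes it, giving 6-[(10S)-10-[2,4-bis(methoxymethoxy)phenyl]-8-hydroxy-2-methyl-6-oxo-10-(triethylsilyloxy)dec-2-en-5-yl]-2,2-dimethyl-4H-1,3-dioxin-4-one F10, and Dess–Martin periodinane would oxidize the new carbinol, returning at 12.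

## Further compounds

F1 | step 9 | methyl 4-[(2S)-2-[2,4-bis(methoxymethoxy)phenyl]-4-oxo-2,3-dihydro-4H-pyran-6-yl]-7-methyl-3-oxooct-6-enoate | COC(=O)CC(=O)C(CC=C(C)C)C1=CC(=O)C[C@@H](c2ccc(OCOC)cc2OCOC)O1
F2 | step 10 | (2S)-2-[2,4-bis(methoxymethoxy)phenyl]-5-hydroxy-7-(methoxymethoxy)-8-(3-methylbut-2-enyl)chroman-4-one | CC(C)=CCc1c(OCOC)cc(O)c2c1O[C@H](c1ccc(OCOC)cc1OCOC)CC2=O
F3 | step 10 | (2S)-2-[2,4-bis(methoxymethoxy)phenyl]-5-hydroxy-6-iodo-7-(methoxymethoxy)-8-(3-methylbut-2-enyl)chroman-4-one | CC(C)=CCc1c(OCOC)c(I)c(O)c2c1O[C@H](c1ccc(OCOC)cc1OCOC)CC2=O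
F4 | step 10 | (2S)-2-[2,4-bis(methoxymethoxy)phenyl]-5-hydroxy-7-(methoxymethoxy)-6-[(E)-3-methylbut-1-enyl]-8-(3-methylbut-2-enyl)chroman-4-one | CC(C)=CCc1c(OCOC)c(/C=C/C(C)C)c(O)c2c1O[C@H](c1ccc(OCOC)cc1OCOC)CC2=O
F5 | step 11 | tributyl[(E)-3-methylbut-1-enyl]stannane | CCCC[Sn](CCCC)(CCCC)/C=C/C(C)C
F6 | step 12 | (2S)-2-(2,4-dihydroxyphenyl)-5,7-dihydroxy-6-iodo-8-(3-methylbut-2-enyl)chroman-4-one | CC(C)=CCc1c(O)c(I)c(O)c2c1O[C@H](c1ccc(O)cc1O)CC2=O
F7 | step 12 | (2S)-2-[2,4-bis(tert-butyldimethylsilyloxy)phenyl]-7-(tert-butyldimethylsilyloxy)-5-hydroxy-6-iodo-8-(3-methylbut-2-enyl)chroman-4-one | CC(C)=CCc1c(O[Si](C)(C)C(C)(C)C)c(I)c(O)c2c1O[C@H](c1ccc(O[Si](C)(C)C(C)(C)C)cc1O[Si](C)(C)C(C)(C)C)CC2=O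
F8 | step 12 | (2S)-2-[2,4-bis(tert-butyldimethylsilyloxy)phenyl]-7-(tert-butyldimethylsilyloxy)-5-hydroxy-6-[(E)-3-methylbut-1-enyl]-8-(3-methylbut-2-enyl)chroman-4-one | CC(C)=CCc1c(O[Si](C)(C)C(C)(C)C)c(/C=C/C(C)C)c(O)c2c1O[C@H](c1ccc(O[Si](C)(C)C(C)(C)C)cc1O[Si](C)(C)C(C)(C)C)CC2=O
F9 | step 7 | (3S)-3-[2,4-bis(methoxymethoxy)phenyl]-3-(triethylsilyloxy)propanal | O=CC[C@H](O[Si](CC)(CC)CC)c1ccc(OCOC)cc1OCOC
F10 | step 7 | 6-[(10S)-10-[2,4-bis(methoxymethoxy)phenyl]-8-hydroxy-2-methyl-6-oxo-10-(triethylsilyloxy)dec-2-en-5-yl]-2,2-dimethyl-4H-1,3-dioxin-4-one (epimers at C5 and C8) | CC(C)=CCC(C1=CC(=O)OC(C)(C)O1)C(=O)CC(O)C[C@H](O[Si](CC)(CC)CC)c1ccc(OCOC)cc1OCOC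
A1 | alternative 1 | 5-ethoxy-4-[(E)-3-methylbut-1-enyl]-2-(3-methylbut-2-enyl)-3-(triisopropylsilyloxy)phenol | CC(C)=CCc1c(O[Si](C(C)C)(C(C)C)C(C)C)c(/C=C/C(C)C)c(OCC)cc1O
A2 | alternative 1 | 3-ethoxy-2-[(E)-3-methylbut-1-enyl]cyclobut-2-en-1-one | CCOC1=C(/C=C/C(C)C)C(=O)C1
A3 | alternative 1 | triisopropyl[(5-methylhex-4-en-1-ynyl)oxy]silane | CC(C)=CCC#CO[Si](C(C)C)(C(C)C)C(C)C
A4 | alternative 2 | (2S)-2-[2,4-bis(tert-butyldimethylsilyloxy)phenyl]-5,7-bis(tert-butyldimethylsilyloxy)-6-[(E)-3-methylbut-1-enyl]-8-(3-methylbut-2-enyl)chroman-4-one | CC(C)=CCc1c(O[Si](C)(C)C(C)(C)C)c(/C=C/C(C)C)c(O[Si](C)(C)C(C)(C)C)c2c1O[C@H](c1ccc(O[Si](C)(C)C(C)(C)C)cc1O[Si](C)(C)C(C)(C)C)CC2=O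
A5 | alternative 2 | 1-[2-{[2,4-bis(tert-butyldimethylsilyloxy)phenyl]methoxy}-4,6-bis(tert-butyldimethylsilyloxy)-5-[(E)-3-methylbut-1-enyl]-3-(3-methylbut-2-enyl)phenyl]-2-diazoethanone | CC(C)=CCc1c(O[Si](C)(C)C(C)(C)C)c(/C=C/C(C)C)c(O[Si](C)(C)C(C)(C)C)c(C(=O)C=[N+]=[N-])c1OCc1ccc(O[Si](C)(C)C(C)(C)C)cc1O[Si](C)(C)C(C)(C)C
A6 | alternative 3 | 2-[2,4-bis(methoxymethoxy)phenyl]-5,7-bis(methoxymethoxy)-6-[(E)-3-methylbut-1-enyl]-8-(3-methylbut-2-enyl)chromen-4-one | CC(C)=CCc1c(OCOC)c(/C=C/C(C)C)c(OCOC)c2c1OC(c1ccc(OCOC)cc1OCOC)=CC2=O
A7 | alternative 3 | 2-iodo-3,5-bis(methoxymethoxy)-4-[(E)-3-methylbut-1-enyl]-6-(3-methylbut-2-enyl)phenol | CC(C)=CCc1c(O)c(I)c(OCOC)c(/C=C/C(C)C)c1OCOC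
A8 | alternative 3 | 1-ethynyl-2,4-bis(methoxymethoxy)benzene | C#Cc1ccc(OCOC)cc1OCOC
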